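Maple, at the colder temperature, holds 36.6% of target at its last reading, more than cedar's 34.2%, yet maple was charged with less other conformer, so I do the accounts on the substrate charged.

in all of them: substrate 1.1 M; catalyst 2.5 mol%
- maple: other conformer 0.70 equiv; temperature 8 °C; run made earlier
- cedar: other conformer 1.1 equiv; temperature 35 °C; run made earlier
- Wednesday's: other conformer 0.500 equiv; temperature 20 °C; time 30 h
- Saturday's: other conformer 0.500 equiv; temperature 45 °C; time 30 h
- Monday's: other conformer 0.500 equiv; temperature −5 °C; time 30 h

| run | time / h | target / % |
|---|---|---|
| maple | 2.50 | 4.0 |
| maple | 10.0 | 15.8 |
| maple | 15.0 | 20.8 |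
| maple | 20.0 | 25.7 |
| maple | 40.0 | 36.6 |
| cedar | 0.667 | 10.1 |
| cedar | 1.33 | 16.6 |
| cedar | 2.50 | 26.0 |
| cedar | 5.00 | 32.6 |
| cedar | 10.0 | 34.2 |

(scatter of a reading: 0.5 percentage points)

- percent here means substrate units held: one side product or self-condensation product counts as two
- on the list of suspects stand: substrate <-> other conformer; catalyst + other conformer -> catalyst + isomer of the product; substrate + target -> side product; 2 other conformer -> self-condensation product; substrate + catalyst -> catalyst + target
- in a conversion other conformer counts as not yet reacted

1. which flask leads in amount of target, in percent of the substrate and other conformer together charged ("all alike" within 1.5 percentage points) (Wednesday's / Saturday's / Monday's / all alike)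
2. how much target is there at the end, in percent of the substrate and other conformer together charged: Wednesday's
3. how much target is there at the end, in percent of the substrate and other conformer together charged: Saturday's
4. how much target is there at the end, in percent of the substrate and other conformer together charged: Monday's

Cedar has nearly stopped, and dividing its last reading by its substrate share gives 71.8%. I call this the keep: target at the stop per substrate charged, with other conformer outside the base. Maple is still climbing, but its readings at 20.0 h and 40.0 h are spaced for a simple exponential, which points to a stop at 44.6% and a keep of 75.9%.

The same curves give the rate of the approach, 0.0429 h⁻¹ for maple and 0.571 h⁻¹ for cedar, and one over that rate is the clock, the time constant of the approach. Control passes from clock to keep where the clock equals the time allowed.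

Wednesday's stands near the middle of maple and cedar, so I take the geometric mean, 0.157 h⁻¹. Monday's lies about as far below maple in temperature as Wednesday's lies above it, so I step down from maple's rate by the same factor, which gives 0.0118 h⁻¹. Monday's clock of 84.7 h is longer than the 30 h allowed, while Wednesday's 6.37 h is shorter.

My ledger for these flasks opens with 33.3% of the charge as other conformer, which I book away from target, and 66.7% as substrate. In my estimate each flask then takes its keep and, where the clock matters, its unfinished part, and Wednesday's comes out ahead:

- Wednesday's closes at 48.8%.
- Saturday's, hotter than cedar, takes a keep one step lower and closes at 46.5%.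
- Monday's, cut short by its clock, reaches 15.1%.

The forecast also names Wednesday's, with 51% for Wednesday's, 46% for Saturday's and 14% for Monday's, and holds that “the other conformer feeds back little”; its figures stand within about two points of mine.

The flasks give 50.4% for Wednesday's, 45.3% for Saturday's and 14.1% for Monday's, so Wednesday's leads.

    substrate ⇌ other conformer (K = 0.705, k = 0.00663 h⁻¹, Ea = 112 kJ mol⁻¹, ΔH = −34.0 kJ mol⁻¹)
    catalyst + other conformer → catalyst + isomer of the product (k = 12.2 L mol⁻¹ h⁻¹, Ea = 46.0 kJ mol⁻¹)
    substrate + target → side product (k = 0.0243 L mol⁻¹ h⁻¹, Ea = 87.0 kJ mol⁻¹)
    2 other conformer → self-condensation product (k = 0.104 L mol⁻¹ h⁻¹, Ea = 83.0 kJ mol⁻¹)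
    substrate + catalyst → catalyst + target (k = 3.65 L mol⁻¹ h⁻¹, Ea = 66.0 kJ mol⁻¹)
    (constants at 20 °C)

Saturday's closes with a keep of 67.9%, lower than cedar's 71.8%. A neighbour of Saturday's, charged with 0.120 equiv of other conformer at the same temperature, opens its ledger with a substrate share of 89.3%, and Saturday's keep books 60.7% of target there. That neighbour gives 56.6%, a keep of 63.4%. Its isomer of the product stands at 16.6%, more than the 10.7% charged there as other conformer, and its side product at 24.4%, more than Saturday's 21.4%.

The readings were generated by integration for substances that don't exist; noise was put on by code.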